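**Plan**
1. Retrosynthesis: the O2–C3 bond of the 1,2-dioxane is cut last (the C6 peroxide displaces the ring oxygen of a cis-β-lactone on C1–C2–C3, so the carboxylic acid of the target is the leaving group). Then O1–C6 is cut (H2O2 opens a cyclopropylmethyl unit with inversion, breaking a temporary C4–C6 bond), then C6–C7 (B-alkyl Suzuki–Miyaura) and ring A of the decalin (Diels–Alder).
2. Enabling feature: C3 carries O2 and is β to the C1 carboxyl group, so the acid and the C3–O bond can be stored in a strained four-membered lactone (C1, C2, C3, O). C6 carries only CH3 and a CH2CH2 chain, which a chair cannot tell apart, so both C–O bonds are made by invertive substitution at carbons set by chiral reagents.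
3. Forward order: ring B (steps 1–5), ring A (6–7), side chain (8–9), cyclopropane closed (10) and opened (11), aldehyde (12–14), β-lactone closed (15), 1,2-dioxane closed last (16), which also frees the acid.
4. Stereochemistry: C8' by asymmetric conjugate addition, C9' by anti-alkylation next to C8', C5' by facial control in the Diels–Alder step, C6 by asymmetric Simmons–Smith cyclopropanation followed by inversion, C2 and C3 by asymmetric ketene–aldehyde cycloaddition, with C3 inverted in the key step.

Key step: step 16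

Numbering: C1–C6 is the acid chain (C1 carboxyl, C3 and C6 the dioxane carbons), C7–C8 the linker, C1'–C10' the decalin (C1'=C10', gem-dimethyl on C4'). Dec = (1R,2R,4aS)-1,2,5,5-tetramethyl-1,2,3,4,4a,5,6,7-octahydronaphthalen-1-yl, the decalin unit of the target bonded through C9'.
Assumption: the facial sense of each chiral controller is taken from its behaviour with simple substrates; if it proved opposite, the mirror-image or pseudoenantiomeric controller would be used.

**Step 1**
Reactants: 1 cyclohex-2-en-1-one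
Product: 4 (3R)-2-(hydroxymethylidene)-3-methylcyclohexan-1-one, via methylzinc enolate 2 (not isolated), via lithium zincate enolate 3 (not isolated)
Conditions: Me2Zn, Cu(OTf)2 (2 mol %), (R)-BINOL N,N-bis[(S)-1-phenylethyl]phosphoramidite (4 mol %), toluene, −30 °C; MeLi, THF, −78 °C; HCO2CH2CF3, −78 to 0 °C; aq. HCl
Reagents that add atoms: dimethylzinc C[Zn]C; 2,2,2-trifluoroethyl formate O=COCC(F)(F)F
Why: Copper-catalysed asymmetric conjugate addition sets C8' (R) under ligand control, and the regiodefined enolate, activated as its zincate, undergoes Claisen-type C-formylation at C9' only.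

**Step 2**
Reactants: 4 (3R)-2-(hydroxymethylidene)-3-methylcyclohexan-1-one
Product: 5 (1S,2R)-1,2-dimethyl-6-oxocyclohexane-1-carbaldehyde
Conditions: MeI, K2CO3, acetone, reflux
Reagents that add atoms: iodomethane IC
Why: C-alkylation of the β-dicarbonyl enolate should occur anti to the neighbouring C8' methyl, which sits pseudoaxial to avoid allylic 1,3-strain, so the new C9' methyl is trans to it and the formyl carbon (future C8) is cis.

**Step 3**
Reactants: 5 (1S,2R)-1,2-dimethyl-6-oxocyclohexane-1-carbaldehyde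
Product: 6 (2R,3R)-2-ethenyl-2,3-dimethylcyclohexan-1-one
Conditions: Ph3PCH3Br, KOtBu, THF, 0 °C
Reagents that add atoms: methyltriphenylphosphonium bromide C[P+](c1ccccc1)(c1ccccc1)c1ccccc1.[Br-]
Why: Wittig methylenation is chemoselective for the aldehyde over the hindered ketone next to the quaternary carbon.

**Step 4**
Reactants: 6 (2R,3R)-2-ethenyl-2,3-dimethylcyclohexan-1-one
Product: 8 (5R,6R)-6-ethenyl-5,6-dimethylcyclohex-1-en-1-yl trifluoromethanesulfonate, via potassium enolate 7 (not isolated)
Conditions: KN(SiMe3)2, THF, −78 °C; PhNTf2, −78 to 0 °C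
Reagents that add atoms: N-phenylbis(trifluoromethanesulfonimide) O=S(=O)(N(c1ccccc1)S(=O)(=O)C(F)(F)F)C(F)(F)F
Why: The ketone can enolise only toward C5' because C9' is quaternary, so O-sulfonylation of the enolate gives a single enol triflate.

**Step 5**
Reactants: 8 (5R,6R)-6-ethenyl-5,6-dimethylcyclohex-1-en-1-yl trifluoromethanesulfonate
Product: 9 (5R,6R)-1,6-diethenyl-5,6-dimethylcyclohex-1-ene
Conditions: CH2=CHSnBu3, Pd(PPh3)4 (5 mol %), LiCl, THF, reflux
Reagents that add atoms: tributyl(vinyl)stannane C=C[Sn](CCCC)(CCCC)CCCC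
Why: Stille coupling of an enol triflate with a vinylstannane gives the 1-vinylcyclohexene diene without touching the stereocentres.

**Step 6**
Reactants: 9 (5R,6R)-1,6-diethenyl-5,6-dimethylcyclohex-1-ene; 10 2-methylprop-2-enal (methacrolein)
Product: 11 (5R,6R,8aR)-5-ethenyl-1,5,6-trimethyl-1,2,3,5,6,7,8,8a-octahydronaphthalene-1-carbaldehyde (C1 epimers)
Conditions: Me2AlCl (30 mol %), CH2Cl2, −78 to −20 °C
Reagents that add atoms: none
Why: In this Lewis acid catalysed Diels–Alder reaction the formyl-bearing carbon bonds to C5' (ortho regiochemistry), and the dienophile should approach anti to the pseudoaxial C9' vinyl group, placing H-5' cis to it; the C4' configuration is erased in step 7.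

**Step 7**
Reactants: 11 the Diels–Alder aldehyde
Product: 13 (5R,6R,8aS)-5-ethenyl-1,1,5,6-tetramethyl-1,2,3,5,6,7,8,8a-octahydronaphthalene (Dec–CH=CH2), via hydrazone 12 (not isolated)
Conditions: N2H4·H2O, KOH, diethylene glycol, 130 then 200 °C
Reagents that add atoms: none
Why: Wolff–Kishner reduction (Huang-Minlon conditions) turns the non-enolisable neopentyl aldehyde into the second C4' methyl group while the isolated alkenes stay inert.

**Step 8**
Reactants: 14 but-2-yn-1-ol
Product: 16 (2Z)-3-iodobut-2-en-1-ol, via cyclic alkenylaluminate 15 (not isolated)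
Conditions: NaAlH2(OCH2CH2OCH3)2, THF, 0 °C to rt; N-iodosuccinimide, −78 °C
Reagents that add atoms: N-iodosuccinimide O=C1CCC(=O)N1I
Why: Alkoxide-directed trans-hydroalumination of the propargylic alcohol places aluminium on C3, and iododealumination with retention gives the (Z)-vinyl iodide.

**Step 9**
Reactants: 13 Dec–CH=CH2; 16 (2Z)-3-iodobut-2-en-1-ol
Product: 18 (2Z)-3-methyl-5-Dec-pent-2-en-1-ol, via B-alkyl-9-BBN 17 (not isolated)
Conditions: 9-BBN, THF, 0 °C to rt; then 16, PdCl2(dppf) (5 mol %), AsPh3, Cs2CO3, DMF/H2O, rt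
Reagents that add atoms: none
Why: 9-BBN hydroborates only the monosubstituted vinyl group (anti-Markovnikov), and the B-alkyl Suzuki–Miyaura coupling keeps the geometry of the vinyl iodide, giving the (Z)-trisubstituted allylic alcohol.

**Step 10**
Reactants: 18 (2Z)-3-methyl-5-Dec-pent-2-en-1-ol
Product: 19 [(1R,2S)-2-methyl-2-(2-Dec-ethyl)cyclopropyl]methanol
Conditions: Et2Zn, CH2I2, DME, CH2Cl2, −10 °C; 18 premixed with (4S,5S)-2-butyl-N,N,N',N'-tetramethyl-1,3,2-dioxaborolane-4,5-dicarboxamide (1.2 equiv), −10 °C to rt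
Reagents that add atoms: diiodomethane ICI
Why: Dioxaborolane-controlled asymmetric Simmons–Smith cyclopropanation delivers CH2 (the future C5) to one face of the allylic alkoxide with retention of alkene geometry, so the Z geometry and the ligand together fix C6 as S and create the temporary C4–C6 bond.

**Step 11**
Reactants: 19 [(1R,2S)-2-methyl-2-(2-Dec-ethyl)cyclopropyl]methanol
Product: 21 (3R)-3-methyl-1-Dec-hex-5-en-3-yl hydroperoxide, via cyclopropylmethyl mesylate 20 (not isolated)
Conditions: (MeSO2)2O, 2,6-lutidine, CH2Cl2, −40 °C; anhydrous H2O2 in Et2O (10 equiv), −40 to 0 °C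
Reagents that add atoms: hydrogen peroxide OO
Why: Proposed new method: ionisation of the primary cyclopropylmethyl mesylate is assisted by the C4–C6 bond and gives a non-classical cyclopropylcarbinyl cation whose charge rests on the quaternary C6. H2O2 in large excess should attack C6 from the side opposite the breaking C4–C6 bond, so C6 is inverted to R and C3=C4 is released as a vinyl group. The closest known reaction types are the stereoinvertive cyclopropylcarbinyl-to-homoallyl substitution at quaternary carbon with halide, water or alcohol nucleophiles and the acid-promoted opening of 2,2-disubstituted oxetanes by H2O2 with inversion.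

**Step 12**
Reactants: 21 (3R)-3-methyl-1-Dec-hex-5-en-3-yl hydroperoxide
Product: 22 triethyl{[(3R)-3-methyl-1-Dec-hex-5-en-3-yl]peroxy}silane
Conditions: Et3SiCl, imidazole, DMF, 0 °C
Reagents that add atoms: chlorotriethylsilane CC[Si](Cl)(CC)CC
Why: O-silylation of the hydroperoxide gives a silyl peroxide that should tolerate the borane, the oxidant and the amine base of the next three steps.

**Step 13**
Reactants: 22 the silyl peroxide
Product: 24 (4R)-4-methyl-6-Dec-4-[(triethylsilyl)peroxy]hexan-1-ol, via alkylborane 23 (not isolated)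
Conditions: 9-BBN, THF, 0 °C to rt; NaBO3·4H2O, H2O, rt
Reagents that add atoms: sodium perborate [Na+].[Na+].O[B-]1(O)OO[B-](O)(O)OO1
Why: Anti-Markovnikov hydroboration–oxidation of the only monosubstituted alkene gives the primary alcohol at C3, while the hindered ring alkene and the silyl peroxide should not react with 9-BBN at room temperature.

**Step 14**
Reactants: 24 the primary alcohol
Product: 25 (4R)-4-methyl-6-Dec-4-[(triethylsilyl)peroxy]hexanal
Conditions: Dess–Martin periodinane, CH2Cl2, 0 °C to rt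
Reagents that add atoms: none
Why: Dess–Martin oxidation gives the aldehyde under near-neutral conditions that leave the silyl peroxide intact.

**Step 15**
Reactants: 25 the aldehyde; 26 propanoyl chloride
Product: 28 (3S,4R)-3-methyl-4-{(3R)-3-methyl-5-Dec-3-[(triethylsilyl)peroxy]pentyl}oxetan-2-one (cis-β-lactone), via methylketene 27 (not isolated)
Conditions: O-trimethylsilylquinidine (10 mol %), LiClO4 (1 equiv), iPr2NEt, CH2Cl2/Et2O, −78 °C
Reagents that add atoms: none
Why: The cinchona-alkaloid-catalysed acyl halide–aldehyde cyclocondensation (ketene–aldehyde [2+2] through the ammonium enolate) gives the cis-3,4-disubstituted β-lactone under catalyst control, setting C2 as S and C3 as R, the latter to be inverted in step 16.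

**Step 16**
Reactants: 28 the cis-β-lactone
Product: 31 mycaperoxide H, via peroxide anion salt 29 (not isolated), via carboxylate salt 30 (not isolated)
Conditions: Bu4NF (1.1 equiv), THF (0.005 M), −40 to 0 °C; aq. HCl to pH 3
Reagents that add atoms: none
Why: Proposed new method: fluoride removes the silyl group and the tertiary peroxide anion on C6 attacks C3, the β-carbon of the β-lactone, in an intramolecular SN2 reaction with alkyl–oxygen cleavage, so the carboxylate of the target is the leaving group and about 23 kcal/mol of ring strain is released. The closest known reaction types are SN2 opening of β-lactones at the β-carbon by azide, thiolate or sulfonamide anions and by tethered ether oxygens, and the 6-exo-tet closure of hydroperoxides onto secondary sulfonates that gives 1,2-dioxanes. The 1,2-dioxane (O1, O2, C3, C4, C5, C6) closes in the 6-exo-tet mode. C3 is the only stereocentre formed and is set by inversion of the 3R lactone carbon to 3S, while C2 and C6 pass through unchanged, so the 2,3-anti and 3,6 relationships do not depend on ring conformation. The step needs alkyl–oxygen over acyl–oxygen cleavage and substitution over elimination: attack at the carbonyl would need an eight-membered cyclic perester and is disfavoured by the hindered tertiary peroxide and high dilution, and a β-lactone cannot lose its β-oxygen by the E1cB path open to acyclic β-sulfonyloxy esters.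

**Compound list**
1 | cyclohex-2-en-1-one | O=C1C=CCCC1 | starting material
2 | methylzinc (3R)-3-methylcyclohex-1-en-1-olate | C[Zn]OC1=C[C@H](C)CCC1 | intermediate
3 | lithium dimethyl[(3R)-3-methylcyclohex-1-en-1-olato]zincate | C[Zn-](C)OC1=C[C@H](C)CCC1.[Li+] | intermediate
4 | (3R)-2-(hydroxymethylidene)-3-methylcyclohexan-1-one | OC=C1C(=O)CCC[C@H]1C | intermediate
5 | (1S,2R)-1,2-dimethyl-6-oxocyclohexane-1-carbaldehyde | O=C[C@@]1(C)C(=O)CCC[C@H]1C | intermediate
6 | (2R,3R)-2-ethenyl-2,3-dimethylcyclohexan-1-one | C=C[C@@]1(C)C(=O)CCC[C@H]1C | intermediate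
7 | potassium (5R,6R)-6-ethenyl-5,6-dimethylcyclohex-1-en-1-olate | C=C[C@@]1(C)C([O-])=CCC[C@H]1C.[K+] | intermediate
8 | (5R,6R)-6-ethenyl-5,6-dimethylcyclohex-1-en-1-yl trifluoromethanesulfonate | C=C[C@@]1(C)C(OS(=O)(=O)C(F)(F)F)=CCC[C@H]1C | intermediate
9 | (5R,6R)-1,6-diethenyl-5,6-dimethylcyclohex-1-ene | C=C[C@@]1(C)C(C=C)=CCC[C@H]1C | intermediate
10 | 2-methylprop-2-enal | CC(=C)C=O | starting material
11 | (5R,6R,8aR)-5-ethenyl-1,5,6-trimethyl-1,2,3,5,6,7,8,8a-octahydronaphthalene-1-carbaldehyde, C1 epimers, H-8a cis to the ethenyl group | C=C[C@@]1(C)C2=CCCC(C)(C=O)[C@@H]2CC[C@H]1C | intermediate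
12 | hydrazone of 11 | C=C[C@@]1(C)C2=CCCC(C)(C=NN)[C@@H]2CC[C@H]1C | intermediate
13 | (5R,6R,8aS)-5-ethenyl-1,1,5,6-tetramethyl-1,2,3,5,6,7,8,8a-octahydronaphthalene (Dec–CH=CH2) | C=C[C@@]1(C)C2=CCCC(C)(C)[C@@H]2CC[C@H]1C | intermediate
14 | but-2-yn-1-ol | CC#CCO | starting material
15 | sodium cyclic alkenylaluminate from 14 (Al on C3 and on O, two 2-methoxyethoxy groups) | CC1=CCO[Al-]1(OCCOC)OCCOC.[Na+] | intermediate
16 | (2Z)-3-iodobut-2-en-1-ol | C/C(I)=C/CO | intermediate
17 | 9-(2-Dec-ethyl)-9-borabicyclo[3.3.1]nonane | B1(CC[C@@]3(C)C4=CCCC(C)(C)[C@@H]4CC[C@H]3C)C2CCCC1CCC2 | intermediate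
18 | (2Z)-3-methyl-5-Dec-pent-2-en-1-ol | OC/C=C(/C)CC[C@@]1(C)C2=CCCC(C)(C)[C@@H]2CC[C@H]1C | intermediate
19 | [(1R,2S)-2-methyl-2-(2-Dec-ethyl)cyclopropyl]methanol (CH2OH cis to the Dec-ethyl chain) | OC[C@@H]1C[C@]1(C)CC[C@@]2(C)C3=CCCC(C)(C)[C@@H]3CC[C@H]2C | intermediate
20 | methanesulfonate of 19 | CS(=O)(=O)OC[C@@H]1C[C@]1(C)CC[C@@]2(C)C3=CCCC(C)(C)[C@@H]3CC[C@H]2C | intermediate
21 | (3R)-3-methyl-1-Dec-hex-5-en-3-yl hydroperoxide | C=CC[C@](C)(OO)CC[C@@]1(C)C2=CCCC(C)(C)[C@@H]2CC[C@H]1C | intermediate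
22 | triethyl{[(3R)-3-methyl-1-Dec-hex-5-en-3-yl]peroxy}silane | C=CC[C@](C)(OO[Si](CC)(CC)CC)CC[C@@]1(C)C2=CCCC(C)(C)[C@@H]2CC[C@H]1C | intermediate
23 | B-alkyl-9-BBN from 22 (boron on the terminal carbon, C6 configuration as in 22) | B1(CCC[C@](C)(OO[Si](CC)(CC)CC)CC[C@@]3(C)C4=CCCC(C)(C)[C@@H]4CC[C@H]3C)C2CCCC1CCC2 | intermediate
24 | (4R)-4-methyl-6-Dec-4-[(triethylsilyl)peroxy]hexan-1-ol | OCCC[C@](C)(OO[Si](CC)(CC)CC)CC[C@@]1(C)C2=CCCC(C)(C)[C@@H]2CC[C@H]1C | intermediate
25 | (4R)-4-methyl-6-Dec-4-[(triethylsilyl)peroxy]hexanal | O=CCC[C@](C)(OO[Si](CC)(CC)CC)CC[C@@]1(C)C2=CCCC(C)(C)[C@@H]2CC[C@H]1C | intermediate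
26 | propanoyl chloride | CCC(=O)Cl | starting material
27 | methylketene (prop-1-en-1-one) | CC=C=O | intermediate
28 | (3S,4R)-3-methyl-4-{(3R)-3-methyl-5-Dec-3-[(triethylsilyl)peroxy]pentyl}oxetan-2-one | C[C@@H]1C(=O)O[C@@H]1CC[C@](C)(OO[Si](CC)(CC)CC)CC[C@@]2(C)C3=CCCC(C)(C)[C@@H]3CC[C@H]2C | intermediate
29 | tetrabutylammonium peroxide (C6–O–O−) of the desilylated lactone | C[C@@H]1C(=O)O[C@@H]1CC[C@](C)(O[O-])CC[C@@]2(C)C3=CCCC(C)(C)[C@@H]3CC[C@H]2C.CCCC[N+](CCCC)(CCCC)CCCC | intermediate
30 | tetrabutylammonium salt of mycaperoxide H | C[C@H](C(=O)[O-])[C@@H]1CC[C@@](C)(CC[C@@]2(C)C3=CCCC(C)(C)[C@@H]3CC[C@H]2C)OO1.CCCC[N+](CCCC)(CCCC)CCCC | intermediate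
31 | mycaperoxide H, (2S)-2-[(3S,6R)-6-methyl-6-(2-Dec-ethyl)-1,2-dioxan-3-yl]propanoic acid | C[C@H](C(=O)O)[C@@H]1CC[C@@](C)(CC[C@@]2(C)C3=CCCC(C)(C)[C@@H]3CC[C@H]2C)OO1 | target

Total step count: 16. Longest linear sequence: 15 steps (steps 1–7 and 9–16; step 8 is the side branch).

**Steps most likely to fail**

1. Step 11 (proposed new method). The ionisation may be followed by capture at the primary carbon or ring expansion to a cyclobutyl cation, by proton loss, or by attack of the ring alkene on the developing C6 cation. The inversion may also erode if the cation becomes free. The fallback uses known chemistry but gives up control at C6. It sets out from 13 and comes back at 22. Compound 13 is hydroborated with 9-BBN to 17 as in step 9 and coupled (PdCl2(dppf), Cs2CO3) with 2-bromopenta-1,4-diene F1, made from 2,3-dibromopropene and CH2=CHMgBr with CuI. This gives 2-(2-Dec-ethyl)penta-1,4-diene F2. Isayama–Mukaiyama hydroperoxysilylation (Co(acac)2, O2, Et3SiH, ClCH2CH2Cl) should react at the 1,1-disubstituted alkene through the tertiary radical and give 22 together with its C6 epimer, triethyl{[(3S)-3-methyl-1-Dec-hex-5-en-3-yl]peroxy}silane F3. No facial bias is expected, so the two diastereomers are separated by chromatography and 22 continues at step 13.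

2. Step 16 (proposed new method). The peroxide anion or fluoride may attack the lactone carbonyl and give perester or oligomer, the lactone may open by elimination, or the product may fragment under base. The fallback sets out from 28 and comes back at 31, using only known reaction types and keeping the inversion at C3. LiBH4 reduces the lactone to (2R,3R,6R)-2,6-dimethyl-8-Dec-6-[(triethylsilyl)peroxy]octane-1,3-diol F4. The primary hydroxyl is silylated (tBuMe2SiCl, imidazole) to the 1-O-tert-butyldimethylsilyl ether F5, and the C3 hydroxyl is converted into the 3-O-methanesulfonate F6 (MeSO2Cl, Et3N). Bu4NF then removes both silyl groups and the peroxide anion displaces the mesylate in a 6-exo-tet closure with inversion. No carbonyl group is present, so β-elimination is not favoured. The product is (2R)-2-[(3S,6R)-6-methyl-6-(2-Dec-ethyl)-1,2-dioxan-3-yl]propan-1-ol F7. Oxidation with TEMPO and PhI(OAc)2 gives (2S)-2-[(3S,6R)-6-methyl-6-(2-Dec-ethyl)-1,2-dioxan-3-yl]propanal F8, and buffered NaClO2 gives 31.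

3. Step 6. The cycloaddition may be slow at the hindered diene terminus, the diene may polymerise under the Lewis acid, or the facial selectivity at C5' may be poor. The fallback sets out from 6 and comes back at 13, and puts C5' under thermodynamic control. Ketone 6 is converted (LiN(iPr)2, Me3SiCl) into the trimethylsilyl enol ether of 6 F9. Mukaiyama–Michael addition to 4-methylpent-3-en-2-one (TiCl4, CH2Cl2, −78 °C) gives (2R,3R)-2-ethenyl-2,3-dimethyl-6-(2-methyl-4-oxopentan-2-yl)cyclohexan-1-one F10. Base-mediated aldol condensation (KOH, MeOH, heat) closes ring A to the 2'-oxo derivative of 13 (enone C2'=O, C1'=C10') F11. Its γ-carbon C5' equilibrates through the dienolate to the epimer with both ring B methyl groups equatorial, which is the one needed. Luche reduction (NaBH4, CeCl3·7H2O) gives the 2'-hydroxy derivative of 13 F12, acetylation gives the 2'-acetoxy derivative of 13 F13, and Pd(PPh3)4 with LiBHEt3 delivers hydride to the less hindered allyl terminus C2' to give 13.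

**Further compounds**
F1 | step 11 | 2-bromopenta-1,4-diene | C=CCC(Br)=C
F2 | step 11 | 2-(2-Dec-ethyl)penta-1,4-diene | C=CCC(=C)CC[C@@]1(C)C2=CCCC(C)(C)[C@@H]2CC[C@H]1C
F3 | step 11 | triethyl{[(3S)-3-methyl-1-Dec-hex-5-en-3-yl]peroxy}silane | C=CC[C@@](C)(OO[Si](CC)(CC)CC)CC[C@@]1(C)C2=CCCC(C)(C)[C@@H]2CC[C@H]1C
F4 | step 16 | (2R,3R,6R)-2,6-dimethyl-8-Dec-6-[(triethylsilyl)peroxy]octane-1,3-diol | OC[C@@H](C)[C@H](O)CC[C@](C)(OO[Si](CC)(CC)CC)CC[C@@]1(C)C2=CCCC(C)(C)[C@@H]2CC[C@H]1C
F5 | step 16 | 1-O-tert-butyldimethylsilyl ether of F4 | CC(C)(C)[Si](C)(C)OC[C@@H](C)[C@H](O)CC[C@](C)(OO[Si](CC)(CC)CC)CC[C@@]1(C)C2=CCCC(C)(C)[C@@H]2CC[C@H]1C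
F6 | step 16 | 3-O-methanesulfonate of F5 | CC(C)(C)[Si](C)(C)OC[C@@H](C)[C@H](OS(C)(=O)=O)CC[C@](C)(OO[Si](CC)(CC)CC)CC[C@@]1(C)C2=CCCC(C)(C)[C@@H]2CC[C@H]1C
F7 | step 16 | (2R)-2-[(3S,6R)-6-methyl-6-(2-Dec-ethyl)-1,2-dioxan-3-yl]propan-1-ol | OC[C@@H](C)[C@@H]1CC[C@@](C)(CC[C@@]2(C)C3=CCCC(C)(C)[C@@H]3CC[C@H]2C)OO1
F8 | step 16 | (2S)-2-[(3S,6R)-6-methyl-6-(2-Dec-ethyl)-1,2-dioxan-3-yl]propanal | O=C[C@@H](C)[C@@H]1CC[C@@](C)(CC[C@@]2(C)C3=CCCC(C)(C)[C@@H]3CC[C@H]2C)OO1
F9 | step 6 | trimethylsilyl enol ether of 6 | C=C[C@@]1(C)C(O[Si](C)(C)C)=CCC[C@H]1C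
F10 | step 6 | (2R,3R)-2-ethenyl-2,3-dimethyl-6-(2-methyl-4-oxopentan-2-yl)cyclohexan-1-one, C6 epimers | C=C[C@@]1(C)C(=O)C(C(C)(C)CC(C)=O)CC[C@H]1C
F11 | step 6 | 2'-oxo derivative of 13 (enone C2'=O, C1'=C10') | C=C[C@@]1(C)C2=CC(=O)CC(C)(C)[C@@H]2CC[C@H]1C
F12 | step 6 | 2'-hydroxy derivative of 13, C2' epimers | C=C[C@@]1(C)C2=CC(O)CC(C)(C)[C@@H]2CC[C@H]1C
F13 | step 6 | 2'-acetoxy derivative of 13, C2' epimers | C=C[C@@]1(C)C2=CC(OC(C)=O)CC(C)(C)[C@@H]2CC[C@H]1C
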